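The data come from a simulation with constants of no real substance; noise was put on by code.

- Read from the same alpha run, the constant k for D pairing into G carries a smaller relative error, 1.37%, than the constant c for G decaying into X, 8.33%, but the answer need not follow those errors.

| setting | alpha | beta | north-west | west | north | south-west | south |
|---|---|---|---|---|---|---|---|
| D | 0.010 M | 0.010 M | 0.010 M | 0.0060 M | 0.030 M | 0.0025 M | 0.0050 M |
| Q | 0.30 mM | 0.10 mM | 0.200 mM | 0.200 mM | 0.200 mM | 0.200 mM | 0.200 mM |
| remark | run made earlier | run made earlier |  |  |  |  |  |
| time |  |  | 50 min | 50 min | 50 min | 50 min | 50 min |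

| run | time / min | G / % | D / % |
|---|---|---|---|
| alpha | 2.50 | 5.6 | 91.5 |
| alpha | 5.00 | 10.5 | 86.7 |
| alpha | 8.00 | 15.5 | 80.8 |
| alpha | 15.0 | 23.3 | 69.9 |
| alpha | 30.0 | 30.6 | 55.4 |
| beta | 2.50 | 5.9 | 93.1 |
| beta | 8.00 | 15.7 | 82.4 |
| beta | 15.0 | 24.3 | 71.3 |
| beta | 20.0 | 27.5 | 65.2 |
| beta | 30.0 | 31.1 | 56.1 |

(each reading ± 0.3 percentage points)

- percent here means D units held: one G or X counts as two
- steps thought possible: G <-> X; 2 D <-> G; D + Q -> J

1. all flasks from highest to lowest amount of G, in percent of the D charged, at 50 min (north-west / west / north / south-west / south)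
2. the amount of G, in percent of the D charged of the flask you put first, at 50 min
3. the amount of G, in percent of the D charged of the flask you put last, at 50 min

- Early on, the balance falls short by 2.9 percentage points in alpha and 1 point in beta, close to the Q charged, 3.00% and 1.00% of D. I therefore take one D per Q, with Q the limiting reagent of that side step.
- The reciprocal of [D] then climbs steadily, giving k, counted as D lost, as 0.0432 M⁻¹ s⁻¹ from alpha and 0.0429 M⁻¹ s⁻¹ from beta.
- Work with what is left. In south-west, take the share of D that Q spares and divide it by one plus k times the spared [D] times the time: 70.9%, the fraction left.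
- That leaves 21.1% of the D paired in south-west. With c = 0.0178 min⁻¹ and a roughly steady flux, 66.2% of that survives as G.
- For G in south-west, dropping the Q correction moves the answer by 2.2 points, the error in c by 0.43 points, and the error in k by 0.15 points. The shift from the Q correction is the largest of the 3, so in this estimate the charge of Q comes first, and it is a number you set, not one you fit.
- My reckoning for south-west is 14.0% of G.
- The forecast, which said to “integrate formation against the decay of G”, gave north > north-west > west > south > south-west, top 41.5% (39% to 44%) and low 13.4% (12.4% to 14.4%), a low below mine.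
- The flasks give north > north-west > west > south > south-west, with top 44.4% and low 13.9%.

    G ⇌ X (K = 2.30, k = 3.20 × 10⁻⁴ s⁻¹)
    2 D ⇌ G (K = 1300 M⁻¹, k = 0.0220 M⁻¹ s⁻¹)
    D + Q → J (k = 2.40 M⁻¹ s⁻¹)

- In south-west, half of the turnover of D with Q is behind by 1.99 min and half of the pairing by 21.2 min, and the fraction left of 70.9% stands beside 70.8% of D at 50.0 min. In the neighbour charged with 0.0015 M of D, the same reckoning gives 74.2%, and that flask holds 73.9%.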